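Per cent of the E charged was the unit in which I had to choose the next charge, and the choice was which flask to carry forward for the most Z at 3.0 min.

| setting | north | west | violet | amber | green | ochre | grey |
|---|---|---|---|---|---|---|---|
| E | 4.4 mM | 64 mM | 50 mM | 40 mM | 4.0 mM | 20 mM | 13 mM |
| L | 2.8 mM (held) | 2.8 mM (held) | 2.8 mM (held) | 2.8 mM (held) | 2.8 mM (held) | 2.8 mM (held) | 2.8 mM (held) |
| remark | run made earlier | run made earlier |  |  |  |  |  |
| time |  |  | 3.0 min | 3.0 min | 3.0 min | 3.0 min | 3.0 min |

| north: time / min | north: Z / % | west: time / min | west: Z / % |
|---|---|---|---|
| 0.833 | 68.7 | 0.833 | 23.0 |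
| 1.50 | 72.6 | 1.50 | 40.7 |
| 2.50 | 61.3 | 2.50 | 63.5 |
| 3.00 | 58.3 | 3.00 | 74.6 |

(readings scatter by 0.5 percentage points)

* ranking by amount of Z, in percent of the E charged, from high to low, at 3.0 min (violet / amber / green / ochre / grey)
* the same order at 20 s (violet / amber / green / ochre / grey)
* the amount of Z, in percent of the E charged of the flask you put first, at 3.0 min
* the amount of Z, in percent of the E charged of the flask you put last, at 3.0 min

- the numbers in the tables scatter with a standard deviation of 0.5 percentage points
- at the start none of L is in solution

Rates can be read from the runs. I took north's early loss of E, counting what was not Z as E, which makes the reading a low one. I took north's late fall of Z from its readings at 1.50 min and 3.00 min, and west's steady climb as the feed of L.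

E loss, north: 1.39 min⁻¹

Z loss, north: 0.146 min⁻¹

Feed, west: 0.238 min⁻¹

I assumed that both steps draw on the same dissolved L, so it cancels in their ratio. Z is then made as fast as it is used when the share of E left equals the selectivity factor times the share of Z. I called that share of E the mark, and the factor is 0.105. At west's last Z, the mark is 7.82%.

I assumed the same feed in mM, so a flask's feed in shares goes inversely with its charge. E falls at the feed until the E-loss rate on the share left drops to it, and then decays. Amber starts with its E-loss constant above its feed.

Feed, amber: 0.381 min⁻¹; feed, violet: 0.305 min⁻¹

E left, amber: 5.96%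

E left, violet: 11.9%

By my reckoning violet stood 4.1 percentage points short of the mark, with more E left than the mark, and amber 1.9 points past it, with less. I therefore chose amber for first place.

The forecast differed: violet > amber > ochre > grey > green, top 83%, low 57%, and at the early reading green > grey > ochre > amber > violet. Its words were “Violet should therefore sit near its peak, amber just past it”. I took over its other places and values.

The flasks gave amber > violet > ochre > grey > green, and at the early reading green > grey > ochre > amber > violet.

    E + X → Z + G (k = 15.0 M⁻¹ s⁻¹)
    X + Z ⇌ D + G (K = 3.40, k = 2.00 M⁻¹ s⁻¹)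
    L ⇌ X, rate k3*(csat - [X]) (kL = 0.130 s⁻¹)

Amber held 83.5% of Z, more than green's 56.5%. At 3.00 min amber held E 7.18% against a mark of 8.77%, while violet held E 13.1% against 8.47%. Green, read at 80 s, held Z 74.2%, which puts its mark at 7.79%, and its E stood at 7.77%.

(All runs stem from a simulated flask with made-up constants; scatter was added.)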